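The target is an all-trans 2,3,4-trisubstituted oxolane (ring atoms O1, C2–C5; C2 guaiacyl, C3 hydroxymethyl, C4 carbinol side chain). The route rests on closing the ring at C2–C3 by enantioselective dirhodium-carbenoid insertion into the C2–H bond, which is benzylic and adjacent to O1, with C3 entering as the carbenoid carbon bearing the future hydroxymethyl as an ester and C4 as a ketone. One operation thus builds the oxolane, fixes C2 and, by enolisation, trans C3. The precursor is an acyclic benzylic ether of a 2-diazo-3-oxobutanoate. The C4 ketone then serves to attach the catechol aroyl unit, and C4 and the carbinol centre follow by thermodynamic and Felkin–Anh relay.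

Key step: step 3

Assumption: the enantiomer of the tert-leucinate catalyst Rh2(PTTL)4 that delivers the (2S) centre of 5 is identified in a first run, and the route is written for it.

Step 1
Reactants: 1 (4-benzyloxy-3-methoxyphenyl)methanol; 2 methyl 4-chloro-3-oxobutanoate
Product: 3 methyl 4-{[4-(benzyloxy)-3-methoxyphenyl]methoxy}-3-oxobutanoate
Conditions: NaH (2.2 equiv), THF, 0 °C to rt; then dilute aq. HCl
Reagents that add atoms: none
Why: Williamson etherification in which the second equivalent of NaH holds the chloro keto ester as its enolate (shielding the ester from exchange) while the benzylic alkoxide displaces the activated primary chloride; no stereocentre is formed.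

Step 2
Reactants: 3 methyl 4-{[4-(benzyloxy)-3-methoxyphenyl]methoxy}-3-oxobutanoate
Product: 4 methyl 4-{[4-(benzyloxy)-3-methoxyphenyl]methoxy}-2-diazo-3-oxobutanoate
Conditions: 4-acetamidobenzenesulfonyl azide, Et3N, MeCN, 0 °C to rt
Reagents that add atoms: 4-acetamidobenzenesulfonyl azide, CC(=O)Nc1ccc(cc1)S(=O)(=O)N=[N+]=[N-]
Why: Regitz diazo transfer to the doubly activated methylene of a β-keto ester under mild amine base, which leaves both benzylic ethers untouched.

Step 3
Reactants: 4 methyl 4-{[4-(benzyloxy)-3-methoxyphenyl]methoxy}-2-diazo-3-oxobutanoate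
Product: 5 methyl (2S,3R)-2-[4-(benzyloxy)-3-methoxyphenyl]-4-oxooxolane-3-carboxylate (aryl and ester trans; in equilibrium with its enol)
Conditions: Rh2(PTTL)4 (dirhodium tetrakis[N-phthaloyl-tert-leucinate], 1 mol %) of the handedness that delivers the (2S) centre, CH2Cl2, 0 °C to rt, slow addition of 4
Reagents that add atoms: none
Why: Loss of N2 gives an electrophilic rhodium carbenoid flanked by two carbonyl groups (so no β-hydrogen can be lost), which inserts into the C–H bond five atoms away through a concerted, hydride-transfer-like three-centre transition state, forming the C2–C3 bond and releasing the catalyst. The closest known reaction type is the dirhodium tetracarboxylate-catalysed 1,5 C–H insertion of 4-alkoxy-2-diazo-3-oxo esters and related diazoketones next to ether oxygen, benzyl ethers included, which gives 3-oxo-oxolanes and has an enantioselective version with chiral dirhodium carboxylates. The oxolane closes by C–C bond formation in the 1,5-insertion mode, the five-membered ring being favoured over a four-membered oxonium ylide and over larger-ring attack on the arene. C2 is set by the chiral carboxylate ligands, which tell apart the two enantiotopic benzylic hydrogens, and C3 is set thermodynamically, because the β-keto ester enolises and settles with the ester trans to the aryl group. The step needs site selectivity for the ether C–H bond, secured by its double activation (oxygen lone pair and electron-rich arene) and the ideal 1,5 distance, and it needs enantiotopic-hydrogen selectivity from the catalyst, which is the one real uncertainty of the route.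

Step 4
Reactants: 5 methyl (2S,3R)-2-[4-(benzyloxy)-3-methoxyphenyl]-4-oxooxolane-3-carboxylate
Product: 6 methyl (2R)-2-[4-(benzyloxy)-3-methoxyphenyl]-4-(trifluoromethanesulfonyloxy)-2,5-dihydrofuran-3-carboxylate (same spatial arrangement at C2 as in 5; the descriptor changes only because trigonal C3 now outranks the aryl group)
Conditions: Tf2O, i-Pr2NEt, CH2Cl2, −78 °C
Reagents that add atoms: trifluoromethanesulfonic anhydride, O=S(=O)(OS(=O)(=O)C(F)(F)F)C(F)(F)F
Why: O-sulfonylation of the β-keto ester enol gives the conjugated enol triflate at low temperature; C3 becomes trigonal and C2, which is not acidic in this compound, keeps its configuration.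

Step 5
Reactants: 6 methyl (2R)-2-[4-(benzyloxy)-3-methoxyphenyl]-4-(trifluoromethanesulfonyloxy)-2,5-dihydrofuran-3-carboxylate; 7 [3,4-bis(benzyloxy)phenyl]boronic acid
Product: 8 methyl (2R)-2-[4-(benzyloxy)-3-methoxyphenyl]-4-[3,4-bis(benzyloxy)benzoyl]-2,5-dihydrofuran-3-carboxylate (C2 arrangement unchanged)
Conditions: PdCl2(dppf) (5 mol %), CO (1 atm), anhydrous K2CO3, anisole, 80 °C
Reagents that add atoms: carbon monoxide, [C-]#[O+]
Why: Carbonylative Suzuki–Miyaura coupling, in which oxidative addition of the electron-poor alkenyl triflate, CO insertion to the acylpalladium species, transmetalation from the arylboronate and reductive elimination give the aryl alkenyl ketone, with benzyl ethers and the ester inert.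

Step 6
Reactants: 8 methyl (2R)-2-[4-(benzyloxy)-3-methoxyphenyl]-4-[3,4-bis(benzyloxy)benzoyl]-2,5-dihydrofuran-3-carboxylate
Product: 10 methyl (2S,3S,4S)-2-[4-(benzyloxy)-3-methoxyphenyl]-4-[3,4-bis(benzyloxy)benzoyl]oxolane-3-carboxylate (all-trans), via keto ester epimer mixture 9 (not isolated)
Conditions: Zn dust, AcOH–THF, rt; filter, concentrate; then NaOMe (0.3 equiv), MeOH, 0 °C to rt
Reagents that add atoms: none
Why: Zinc in acetic acid performs the classical 1,4-reduction of a 2-ene-1,4-dicarbonyl compound, and methoxide then epimerises C3 (α to the ester) and C4 (α to the ketone) through their enolates to the all-trans isomer, each substituent ending trans to its neighbours as relayed from the fixed C2 centre.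

Step 7
Reactants: 10 methyl (2S,3S,4S)-2-[4-(benzyloxy)-3-methoxyphenyl]-4-[3,4-bis(benzyloxy)benzoyl]oxolane-3-carboxylate
Product: 11 methyl (2S,3S,4S)-2-[4-(benzyloxy)-3-methoxyphenyl]-4-{(R)-[3,4-bis(benzyloxy)phenyl](hydroxy)methyl}oxolane-3-carboxylate
Conditions: LiBH(s-Bu)3, THF, −78 °C; pH 7 buffer
Reagents that add atoms: none
Why: Felkin–Anh-controlled reduction by a bulky, non-chelating hydride, in which the more substituted ring carbon C3 lies anti to the incoming hydride, the C5 methylene flanks the carbonyl oxygen and attack past the C4 hydrogen should give the (R)-carbinol, whereas a chelate through the ester oxygen would favour the epimer and is therefore avoided; the ester is not reduced at this temperature.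

Step 8
Reactants: 11 methyl (2S,3S,4S)-2-[4-(benzyloxy)-3-methoxyphenyl]-4-{(R)-[3,4-bis(benzyloxy)phenyl](hydroxy)methyl}oxolane-3-carboxylate
Product: 12 (R)-[3,4-bis(benzyloxy)phenyl]{(3S,4R,5S)-5-[4-(benzyloxy)-3-methoxyphenyl]-4-(hydroxymethyl)oxolan-3-yl}methanol
Conditions: LiAlH4, THF, 0 °C; aq. NaOH work-up
Reagents that add atoms: none
Why: Hydride reduction of the methyl ester to the primary alcohol touches no stereocentre and leaves the benzyl ethers intact; the trans arrangement prevents lactonisation of the intermediate alkoxide.

Step 9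
Reactants: 12 (R)-[3,4-bis(benzyloxy)phenyl]{(3S,4R,5S)-5-[4-(benzyloxy)-3-methoxyphenyl]-4-(hydroxymethyl)oxolan-3-yl}methanol
Product: 13 4-[(R)-hydroxy{(3S,4R,5S)-4-(hydroxymethyl)-5-(4-hydroxy-3-methoxyphenyl)oxolan-3-yl}methyl]benzene-1,2-diol (target)
Conditions: H2 (1 atm), 10% Pd/C, EtOAc–EtOH, rt, stopped on complete debenzylation
Reagents that add atoms: none
Why: Hydrogenolysis of the three aryl benzyl ethers under neutral conditions is much faster than cleavage of the benzylic C–O bonds of the oxolane and the carbinol, so stopping at full debenzylation should leave all four stereocentres untouched.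

Compound list
1 | (4-benzyloxy-3-methoxyphenyl)methanol | COc1cc(CO)ccc1OCc1ccccc1 | starting material
2 | methyl 4-chloro-3-oxobutanoate | COC(=O)CC(=O)CCl | starting material
3 | methyl 4-{[4-(benzyloxy)-3-methoxyphenyl]methoxy}-3-oxobutanoate | COC(=O)CC(=O)COCc1ccc(OCc2ccccc2)c(OC)c1 | intermediate
4 | methyl 4-{[4-(benzyloxy)-3-methoxyphenyl]methoxy}-2-diazo-3-oxobutanoate | COC(=O)C(=[N+]=[N-])C(=O)COCc1ccc(OCc2ccccc2)c(OC)c1 | intermediate
5 | methyl (2S,3R)-2-[4-(benzyloxy)-3-methoxyphenyl]-4-oxooxolane-3-carboxylate | COc1cc([C@H]2OCC(=O)[C@@H]2C(=O)OC)ccc1OCc1ccccc1 | intermediate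
6 | methyl (2R)-2-[4-(benzyloxy)-3-methoxyphenyl]-4-(trifluoromethanesulfonyloxy)-2,5-dihydrofuran-3-carboxylate | COc1cc([C@H]2OCC(OS(=O)(=O)C(F)(F)F)=C2C(=O)OC)ccc1OCc1ccccc1 | intermediate
7 | [3,4-bis(benzyloxy)phenyl]boronic acid | OB(O)c1ccc(OCc2ccccc2)c(OCc2ccccc2)c1 | starting material
8 | methyl (2R)-2-[4-(benzyloxy)-3-methoxyphenyl]-4-[3,4-bis(benzyloxy)benzoyl]-2,5-dihydrofuran-3-carboxylate | COc1cc([C@H]2OCC(C(=O)c3ccc(OCc4ccccc4)c(OCc4ccccc4)c3)=C2C(=O)OC)ccc1OCc1ccccc1 | intermediate
9 | methyl (2S)-2-[4-(benzyloxy)-3-methoxyphenyl]-4-[3,4-bis(benzyloxy)benzoyl]oxolane-3-carboxylate, mixture of C3 and C4 epimers | COc1cc([C@H]2OCC(C(=O)c3ccc(OCc4ccccc4)c(OCc4ccccc4)c3)C2C(=O)OC)ccc1OCc1ccccc1 | intermediate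
10 | methyl (2S,3S,4S)-2-[4-(benzyloxy)-3-methoxyphenyl]-4-[3,4-bis(benzyloxy)benzoyl]oxolane-3-carboxylate | COc1cc([C@H]2OC[C@@H](C(=O)c3ccc(OCc4ccccc4)c(OCc4ccccc4)c3)[C@@H]2C(=O)OC)ccc1OCc1ccccc1 | intermediate
11 | methyl (2S,3S,4S)-2-[4-(benzyloxy)-3-methoxyphenyl]-4-{(R)-[3,4-bis(benzyloxy)phenyl](hydroxy)methyl}oxolane-3-carboxylate | COc1cc([C@H]2OC[C@@H]([C@@H](O)c3ccc(OCc4ccccc4)c(OCc4ccccc4)c3)[C@@H]2C(=O)OC)ccc1OCc1ccccc1 | intermediate
12 | (R)-[3,4-bis(benzyloxy)phenyl]{(3S,4R,5S)-5-[4-(benzyloxy)-3-methoxyphenyl]-4-(hydroxymethyl)oxolan-3-yl}methanol | COc1cc([C@H]2OC[C@@H]([C@@H](O)c3ccc(OCc4ccccc4)c(OCc4ccccc4)c3)[C@@H]2CO)ccc1OCc1ccccc1 | intermediate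
13 | 4-[(R)-hydroxy{(3S,4R,5S)-4-(hydroxymethyl)-5-(4-hydroxy-3-methoxyphenyl)oxolan-3-yl}methyl]benzene-1,2-diol | COc1cc([C@H]2OC[C@@H]([C@@H](O)c3ccc(O)c(O)c3)[C@@H]2CO)ccc1O | target

Total step count: 9. Longest linear sequence: 9 steps (from 1 to 13).

Steps most likely to fail

1. Step 3. The catalyst may discriminate too weakly between the two enantiotopic benzylic hydrogens, giving low enantiomeric purity at C2, or the chiral catalyst may divert the carbenoid into ylide or arene-addition pathways. The fallback separates ring construction from enantiocontrol. It sets out from 4, which is decomposed with achiral Rh2(OAc)4 (CH2Cl2, rt) to give the racemic trans keto ester F1. Condensation of F1 with (S)-1-phenylethylamine (cat. AcOH, toluene, molecular sieves) should give two diastereomeric enamino esters: the (2R,1′S) enamino ester F2, which has the C2 arrangement of 5, and the (2S,1′S) enamino ester F3. These would be separated by crystallisation or chromatography. Mild hydrolysis of F2 (aq. AcOH, THF, rt) should then return the β-keto ester, and the fallback rejoins the route at 5.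

2. Step 5. Transmetalation may outrun CO insertion at the electron-poor alkenylpalladium intermediate, giving arylation instead of aroylation. Carbonate may also cause a proton shift from C2, which is vinylogous to the new ketone, so that the ring double bond migrates and the C2 configuration is lost. The fallback replaces the base-activated boron partner by a neutral tin partner in a carbonylative Stille coupling. Commercial 4-bromo-1,2-bis(benzyloxy)benzene undergoes bromine–lithium exchange (n-BuLi, THF, −78 °C) to the aryllithium F4, which is quenched with Bu3SnCl to give the arylstannane F5. The fallback then sets out from 6: coupling with F5 (Pd(PPh3)4, LiCl, CO 1–3 atm, THF, 55 °C) proceeds without base, and the slower tin transmetalation leaves time for CO insertion. It rejoins the route at 8.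

3. Step 7. Facial discrimination in hydride delivery to the aroyl carbonyl may be poor if the C4 stereocentre biases the approach too weakly, giving a mixture of carbinol epimers. The fallback takes stereocontrol from a catalyst instead of the substrate. It sets out from 10, which is reduced with BH3·SMe2 and the (S)-configured methyl oxazaborolidine (Corey–Bakshi–Shibata reduction, toluene, −20 °C). With the aryl group acting as the larger substituent, this catalyst should deliver the (R)-carbinol, and the fallback rejoins the route at 11. It makes no compound outside the list (F0).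

Further compounds
F1 | step 3 | methyl 2-[4-(benzyloxy)-3-methoxyphenyl]-4-oxooxolane-3-carboxylate, racemic trans isomer | COc1cc(C2OCC(=O)C2C(=O)OC)ccc1OCc1ccccc1
F2 | step 3 | methyl (2R)-2-[4-(benzyloxy)-3-methoxyphenyl]-4-{[(1S)-1-phenylethyl]amino}-2,5-dihydrofuran-3-carboxylate | COc1cc([C@H]2OCC(N[C@@H](C)c3ccccc3)=C2C(=O)OC)ccc1OCc1ccccc1
F3 | step 3 | methyl (2S)-2-[4-(benzyloxy)-3-methoxyphenyl]-4-{[(1S)-1-phenylethyl]amino}-2,5-dihydrofuran-3-carboxylate | COc1cc([C@@H]2OCC(N[C@@H](C)c3ccccc3)=C2C(=O)OC)ccc1OCc1ccccc1
F4 | step 5 | [3,4-bis(benzyloxy)phenyl]lithium | [Li]c1ccc(OCc2ccccc2)c(OCc2ccccc2)c1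
F5 | step 5 | [3,4-bis(benzyloxy)phenyl]tributylstannane | CCCC[Sn](CCCC)(CCCC)c1ccc(OCc2ccccc2)c(OCc2ccccc2)c1
F0 | step 7 | none | none
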